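Remark: chroman numbering (O1, C2, C3, C4, C4a, C5 to C8, C8a) is used for every compound, also before the pyran ring exists; C4 of the target works out as R (OH > C4a > C3 > H); BF3·OEt2 in step 1 is promoter and solvent, so that step releases only water.

## Structural features

The target is a chroman: a benzene ring fused across C4a–C8a to a dihydropyran. The benzene ring is fully substituted, with the ring oxygen O1 on C8a, the 3-phenylpropanoyl group on C8, a hydroxyl on C7, a methyl on C6, a hydroxyl on C5 and the pyran carbon C4 on C4a. The pyran ring carries a gem-dimethyl group at C2, a methylene at C3 and the only stereocentre, the secondary carbinol C4 (R). C4 has no stereogenic neighbour (C3 is CH2, C4a is aromatic), so its configuration must come from a reagent or catalyst. The C4 hydroxyl is the fragile group: it is benzylic to a ring with oxygen at both ortho positions and at the para position, so acid or hot base can ionise it to a quinone methide, with racemisation or loss of water to the chromene. The aryl ketone, chelated by the C7 hydroxyl, is open to hydride reduction and, with alkaline peroxide, to Dakin-type cleavage. The real difficulty is twofold. First, the three-carbon unit on C4a lies between O5 and the C8a oxygen, and only closure onto the C8a oxygen (ortho to the ketone) gives the target. Second, oxygen must be placed at C4 rather than C3, on one face, in the presence of the ketone. The key step uses the ortho relationship of the C8a hydroxyl and a prenyl group on C4a: oxidation at C4 creates the oxatriene O=C8a–C4a=C4–C3=C2, which closes O1–C2 and leaves the C3=C4 alkene exactly where the carbinol is needed.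

## Logic of the disconnections

12 to 11: the O5–Si and O7–Si bonds are the last to be broken in the forward sense. The C4 carbinol tolerates neither acid nor strong base, so both phenols are kept under groups that fall to buffered fluoride. This gains nothing in skeleton but makes the preceding steps possible. The final step must therefore be cold and near neutral.

11 to 9 (through 10): the C4–O bond and the C3–H bond are removed to give the C3=C4 alkene. C4 is an isolated stereocentre and the alkene is what the ring-forming step delivers. The precursor becomes achiral. The forward step must put the heteroatom on the benzylic carbon (Markovnikov), choose one alkene face under catalyst control, spare the ketone, and exchange boron in 10 for oxygen with retention.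

9 to 8: the O7–Si bond is cut. A free, chelated phenol next to the ketone would be converted by a borane into a boron chelate that activates the carbonyl towards reduction and supplies protons to the metal alkyl. The cost is one step. The forward demand is silylation of a hindered, hydrogen-bonded phenol without touching the ketone enol.

8 to 6 (through 7): the O1–C2 bond is cut, which opens the pyran ring to a prenyl chain on C4a and a free C8a hydroxyl. This is the largest simplification of the plan: the bicycle becomes a monocyclic, fully substituted benzene that ordinary aromatic substitution can assemble. The forward step must remove hydride from the ArCH2 group only, and only the C8a oxygen may close the ring, which is why O5 is already blocked in 6.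

6 to 5: the O5–Si bond is cut. This protecting group is the regiochemical control element of the ring closure. The forward step must distinguish the hydroxyl para to the ketone from the two chelated ortho hydroxyls.

5 to 3 and 4: the C4a–C4 bond is cut. C4a is the only unsubstituted ring carbon of 3, so carbon alkylation has a single possible site. The forward step must favour carbon over oxygen attack and avoid dearomatising alkylation at the methyl-bearing carbon.

3 to 1 and 2: the bond from C8 to the carbonyl carbon is cut. The two free ring carbons of 1 are equivalent, so acylation gives one constitution and brings in the whole side chain at the outset, on a robust substrate. The forward step must stop at mono-acylation.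

## Other disconnections considered

Alternative 1: Both rings are unravelled at once by cutting C4a–C8a and C7–C8. This leads to the open-chain precursor A1, a 1-methoxy-1,3-bis(silyloxy)diene joined through the future C4–C3–C2–O1 chain to an ynol-ether ynone, with C4 already R and silylated. In the forward step the diene would add across the tethered alkyne in an intramolecular [4+2] cycloaddition. The cyclohexadiene would then expel its methoxy group together with the C4a hydrogen and aromatise to chalcone A2, which still needs saturation of its enone alkene and desilylation.
- In favour: the substitution pattern of the hexasubstituted ring is fixed by connectivity, so no phenol has to be differentiated. The C4 stereocentre can be set in an acyclic fragment by routine asymmetric carbonyl chemistry before any ionisable benzylic position exists. On both points this plan is the equal or the better of the chosen one.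
- Against: A1 combines a hydrolytically labile ketene-acetal diene, a tertiary-alkyl ynol ether that can fragment to a ketene on warming, and a cinnamoyl enone that is a competing dienophile and Michael acceptor. Its assembly would take many linear steps. A2 would need a conjugate reduction that spares the C4–O bond.
- Comparison: both plans close the pyran ring by a pericyclic event. The chosen plan keeps a commercial aromatic core and needs one robust precursor (6), so it is clearly shorter (seven steps) and mechanistically less exposed.

Alternative 2: The C4–C4a bond is cut, which leads to the aryloxy aldehyde A3. With Ti(OiPr)4 and BINOL the titanium aryloxide of a flanking hydroxyl would bind the aldehyde and deliver it to the ortho carbon through a six-membered chelate, closing the pyran ring and setting C4 in chromantriol A4.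
- In favour: the C–C bond and the stereocentre are formed together under catalyst control. A3 is symmetric about its methyl–oxygen axis, so either ortho carbon gives the same constitution and no protecting group is needed to steer the closure. On that point it is better than the chosen plan.
- Against: A3 is a β-aryloxy aldehyde that can lose phenoxide by retro-oxa-Michael reaction, and its tertiary aryl ether must be made at one of three hydroxyls. Asymmetric phenol hydroxyalkylation is best established for activated aldehydes. The product carbinol sits in a Lewis-acidic medium where it can ionise. A4 also lacks the acyl chain, which would have to be introduced at C8 by Friedel–Crafts or Fries chemistry in the presence of the most acid-labile group of the molecule, at the cost of extra protection steps.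
- Comparison: the ring closure is more direct, but the chosen plan installs the acyl group first on a stable phloroglucinol and creates the sensitive carbinol second to last. That ordering is safer and no longer.

Alternative 3: The arene is cut at C5–C6, C7–C8 and C4a–C5, which leads to the chiral dihydropyranyl diazoketone A5 and the siloxyalkyne A6. Irradiation of A5 would give, by Wolff rearrangement, a vinylketene that adds A6 in a [2+2] sense. Four-electron opening of the cyclobutenone and six-electron closure of the dienylketene would then give phenol A7.
- In favour: every ring substituent is placed by the connectivity of the cascade. The two phenolic oxygens emerge differentiated (free at C5, silylated at C7). C4 is set on a small heterocycle before the arene exists. On regiocontrol and stereocontrol it is the equal or the better of the chosen plan.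
- Against: A5 is an acid-sensitive enol-ether diazoketone that needs a photochemical step, and A6 must be prepared. A7 still lacks the C8 acyl chain, so a late acylation would have to be run beside a benzylic silyl ether on a very electron-rich ring.
- Comparison: mechanistically elegant, but longer and more hazardous than a route whose every carbon arrives from three commercial compounds in the first two steps.

Key step: step 4

## Route

Step 1
Reactants: 1 2-methylphloroglucinol; 2 3-phenylpropanoic acid
Product: 3 1-(2,4,6-trihydroxy-3-methylphenyl)-3-phenylpropan-1-one
Conditions: BF3·OEt2 (neat), 90 °C; aq. NaOAc work-up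
Reagents that add atoms: none
Why: Friedel–Crafts (Nencki-type) acylation of a phloroglucinol by a BF3-activated carboxylic acid; the two free ring carbons of 1 are equivalent, so one ketone forms, and the chelated product is deactivated towards a second acylation.

Step 2
Reactants: 3 1-(2,4,6-trihydroxy-3-methylphenyl)-3-phenylpropan-1-one; 4 prenyl bromide
Product: 5 1-[2,4,6-trihydroxy-3-methyl-5-(3-methylbut-2-en-1-yl)phenyl]-3-phenylpropan-1-one
Conditions: 10% aq. KOH, 0 °C, 4 (1.05 equiv) added slowly; then dilute HCl to pH 4
Reagents that add atoms: none
Why: C-alkylation of an acylphloroglucinol phenoxide, an ambident vinylogous enolate; water hydrogen-bonds the oxygens and so favours attack through carbon, and C4a is the only ring carbon that can re-aromatise after alkylation. One equivalent of halide at 0 °C limits O-prenylation and alkylation at the methyl-bearing carbon.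

Step 3
Reactants: 5 1-[2,4,6-trihydroxy-3-methyl-5-(3-methylbut-2-en-1-yl)phenyl]-3-phenylpropan-1-one
Product: 6 1-[4-(tert-butyldimethylsilyloxy)-2,6-dihydroxy-3-methyl-5-(3-methylbut-2-en-1-yl)phenyl]-3-phenylpropan-1-one
Conditions: TBSCl (1.05 equiv), imidazole, DMF, 0 °C
Reagents that add atoms: tert-butyldimethylsilyl chloride, CC(C)(C)[Si](C)(C)Cl
Why: Site-selective phenol silylation; the hydroxyl para to the ketone (O5) is the most acidic and is not hydrogen-bonded to the carbonyl, whereas the two ortho hydroxyls are chelated and less nucleophilic, so one equivalent of silyl chloride should go to O5.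

Step 4
Reactants: 6 1-[4-(tert-butyldimethylsilyloxy)-2,6-dihydroxy-3-methyl-5-(3-methylbut-2-en-1-yl)phenyl]-3-phenylpropan-1-one
Product: 8 1-[5-(tert-butyldimethylsilyloxy)-7-hydroxy-2,2,6-trimethyl-2H-chromen-8-yl]-3-phenylpropan-1-one, via vinyl ortho-quinone methide 7 (not isolated)
Conditions: DDQ (1.1 equiv), PhMe, rt; filtration of the precipitated hydroquinone
Reagents that add atoms: none
Why: DDQ forms a charge-transfer complex with the electron-rich arene and removes hydride from the ArCH2 group, which is both benzylic and allylic; the resulting cation is an O-protonated quinone methide and loses the proton of the C8a hydroxyl to give the (Z)-vinyl ortho-quinone methide 7 (the para C7 hydroxyl can lead only to a para-quinone methide, which cannot cyclise and returns to 7 by proton shuttling). 7 is a 1-oxatriene (O=C8a–C4a=C4–C3=C2) and closes by a thermal disrotatory oxa-6π electrocyclisation that forms O1–C2 and restores the aromatic ring, so the pyran ring is closed in a pericyclic mode without an ionic centre at C2. The closest known reaction type is the DDQ oxidative cyclisation of ortho-prenylphenols to 2,2-dimethyl-2H-chromenes. No stereocentre is created, because C2 carries two methyl groups. The selectivity required is the choice of oxygen: C4a lies between O5 and the C8a oxygen, and the silyl group on O5 leaves only the C8a hydroxyl able to supply the quinone methide carbonyl, since proton loss is far faster than silyl loss. Chemoselectivity rests on the low hydride-donor ability of the other C–H bonds (the C6 methyl is only primary benzylic and the PhCH2CH2CO chain is not activated) and on the use of close to one equivalent of oxidant at room temperature. The medium contains no acid beyond the precipitating hydroquinone, so the C3=C4 alkene and the aryl silyl ether persist.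

Step 5
Reactants: 8 1-[5-(tert-butyldimethylsilyloxy)-7-hydroxy-2,2,6-trimethyl-2H-chromen-8-yl]-3-phenylpropan-1-one
Product: 9 1-[5,7-bis(tert-butyldimethylsilyloxy)-2,2,6-trimethyl-2H-chromen-8-yl]-3-phenylpropan-1-one
Conditions: TBSOTf (1.2 equiv), 2,6-lutidine, CH2Cl2, −78 to 0 °C
Reagents that add atoms: tert-butyldimethylsilyl triflate, CC(C)(C)[Si](C)(C)OS(=O)(=O)C(F)(F)F
Why: Silylation of the one remaining, chelated and hindered phenol with a silyl triflate; 2,6-lutidine is too weak and too hindered to enolise the ketone at this temperature. The free phenol is removed because a borane would turn it into a boron chelate that activates the neighbouring ketone towards reduction.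

Step 6
Reactants: 9 1-[5,7-bis(tert-butyldimethylsilyloxy)-2,2,6-trimethyl-2H-chromen-8-yl]-3-phenylpropan-1-one
Product: 11 1-[(4R)-5,7-bis(tert-butyldimethylsilyloxy)-4-hydroxy-2,2,6-trimethylchroman-8-yl]-3-phenylpropan-1-one, via C4 catechol boronate 10 (not isolated)
Conditions: [Rh(cod)2]OTf (2 mol %), (R)-QUINAP (2.4 mol %), catecholborane (1.3 equiv), THF, 0 °C to rt; then NaBO3·4H2O, THF/H2O, rt
Reagents that add atoms: sodium perborate (supplies the C4 oxygen), [Na+].[O-]OB=O; catecholborane (supplies boron and the catecholate of 10 only, and the new C3 hydrogen of 11), B1Oc2ccccc2O1
Why: Rhodium-catalysed asymmetric Markovnikov hydroboration of a vinylarene (Hayashi–Brown type): B–H oxidative addition, insertion that places rhodium at benzylic C4 as an η3-benzyl species and reductive elimination give 10 by syn addition, with the C4 face chosen by the ligand; the (R) ligand is expected to give 4R by analogy with styrenes and 1,2-dihydronaphthalene, and the (S) ligand is the remedy should the sense be opposite here. Catalysed addition to C=C outruns the uncatalysed carbonyl reduction by catecholborane, and perborate replaces boron by oxygen with retention without Dakin or Baeyer–Villiger attack on the aryl ketone.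

Step 7
Reactants: 11 1-[(4R)-5,7-bis(tert-butyldimethylsilyloxy)-4-hydroxy-2,2,6-trimethylchroman-8-yl]-3-phenylpropan-1-one
Product: 12 1-[(4R)-4,5,7-trihydroxy-2,2,6-trimethyl-3,4-dihydro-2H-chromen-8-yl]-3-phenylpropan-1-one (target)
Conditions: TBAF (2.5 equiv), AcOH (2.5 equiv), THF, 0 °C; pH 7 buffer work-up
Reagents that add atoms: none
Why: Fluoride desilylation of two aryl silyl ethers, driven by the Si–F bond and the good phenoxide leaving groups. Acetic acid buffering keeps the medium near neutral, so the C4 carbinol neither ionises nor eliminates through a quinone methide, and C4 keeps its configuration.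

## Compound list

1 | 2-methylphloroglucinol (2-methylbenzene-1,3,5-triol) | Cc1c(O)cc(O)cc1O | starting material
2 | 3-phenylpropanoic acid | OC(=O)CCc1ccccc1 | starting material
3 | 1-(2,4,6-trihydroxy-3-methylphenyl)-3-phenylpropan-1-one | Cc1c(O)cc(O)c(C(=O)CCc2ccccc2)c1O | intermediate
4 | prenyl bromide (1-bromo-3-methylbut-2-ene) | CC(C)=CCBr | starting material
5 | 1-[2,4,6-trihydroxy-3-methyl-5-(3-methylbut-2-en-1-yl)phenyl]-3-phenylpropan-1-one | Cc1c(O)c(C(=O)CCc2ccccc2)c(O)c(CC=C(C)C)c1O | intermediate
6 | 1-[4-(tert-butyldimethylsilyloxy)-2,6-dihydroxy-3-methyl-5-(3-methylbut-2-en-1-yl)phenyl]-3-phenylpropan-1-one | Cc1c(O)c(C(=O)CCc2ccccc2)c(O)c(CC=C(C)C)c1O[Si](C)(C)C(C)(C)C | intermediate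
7 | (Z)-vinyl ortho-quinone methide, 5-(tert-butyldimethylsilyloxy)-3-hydroxy-4-methyl-6-(3-methylbut-2-en-1-ylidene)-2-(3-phenylpropanoyl)cyclohexa-2,4-dien-1-one | O=C1/C(=C\C=C(C)C)C(O[Si](C)(C)C(C)(C)C)=C(C)C(O)=C1C(=O)CCc2ccccc2 | intermediate (not isolated)
8 | 1-[5-(tert-butyldimethylsilyloxy)-7-hydroxy-2,2,6-trimethyl-2H-chromen-8-yl]-3-phenylpropan-1-one | Cc1c(O)c(C(=O)CCc2ccccc2)c2c(c1O[Si](C)(C)C(C)(C)C)C=CC(C)(C)O2 | intermediate
9 | 1-[5,7-bis(tert-butyldimethylsilyloxy)-2,2,6-trimethyl-2H-chromen-8-yl]-3-phenylpropan-1-one | Cc1c(O[Si](C)(C)C(C)(C)C)c(C(=O)CCc2ccccc2)c2c(c1O[Si](C)(C)C(C)(C)C)C=CC(C)(C)O2 | intermediate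
10 | 1-[(4R)-4-(1,3,2-benzodioxaborol-2-yl)-5,7-bis(tert-butyldimethylsilyloxy)-2,2,6-trimethylchroman-8-yl]-3-phenylpropan-1-one | Cc1c(O[Si](C)(C)C(C)(C)C)c(C(=O)CCc2ccccc2)c2c(c1O[Si](C)(C)C(C)(C)C)[C@H](B3Oc4ccccc4O3)CC(C)(C)O2 | intermediate (not isolated)
11 | 1-[(4R)-5,7-bis(tert-butyldimethylsilyloxy)-4-hydroxy-2,2,6-trimethylchroman-8-yl]-3-phenylpropan-1-one | Cc1c(O[Si](C)(C)C(C)(C)C)c(C(=O)CCc2ccccc2)c2c(c1O[Si](C)(C)C(C)(C)C)[C@H](O)CC(C)(C)O2 | intermediate
12 | 1-[(4R)-4,5,7-trihydroxy-2,2,6-trimethyl-3,4-dihydro-2H-chromen-8-yl]-3-phenylpropan-1-one | Cc1c(O)c(C(=O)CCc2ccccc2)c2c(c1O)[C@H](O)CC(C)(C)O2 | target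

## Step count and least certain steps

Total: 7 steps. Longest linear sequence: 7 steps (1 to 12); 2 and 4 enter as purchased compounds.

Step 4 (key step). The quinone methide is a strong electrophile on a very electron-rich ring, so the likely failures are intermolecular capture of the quinone methide (dimerisation or addition of a second phenol), further hydride abstraction by excess oxidant, and silyl loss from the O5 oxocarbenium form that would open the wrong closure. Fallback without a quinone methide: from 6, selenoetherification with N-(phenylseleno)phthalimide and catalytic camphorsulfonic acid in CH2Cl2 would give, by Markovnikov 6-endo attack of the only free neighbouring oxygen on the seleniranium ion, the racemic 1-[5-(tert-butyldimethylsilyloxy)-7-hydroxy-2,2,6-trimethyl-3-(phenylselanyl)chroman-8-yl]-3-phenylpropan-1-one F1. Oxidation with H2O2 in THF at 0 °C and syn elimination of the selenoxide, whose only β-hydrogens are at C4, would return to the route at 8.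

Step 6. The alkene is flanked by the gem-dimethyl group and by the peri silyloxy group on a fully substituted ring, so insertion may be slow, regiocontrol may leak towards C3, facial selection may be poor, and slow carbonyl reduction by the borane may then compete. Fallback through a ketone: from 9, Mukaiyama hydration (Co(acac)2 cat., PhSiH3, O2, THF/iPrOH), in which hydrogen-atom transfer to C3 gives the benzylic C4 radical, would give the racemic carbinol 1-[5,7-bis(tert-butyldimethylsilyloxy)-4-hydroxy-2,2,6-trimethylchroman-8-yl]-3-phenylpropan-1-one F2. MnO2 in CH2Cl2 would oxidise it to the chroman-4-one 5,7-bis(tert-butyldimethylsilyloxy)-2,2,6-trimethyl-8-(3-phenylpropanoyl)chroman-4-one F3. Noyori transfer hydrogenation with RuCl[(R,R)-TsDPEN](p-cymene) in HCO2H/Et3N, expected by analogy with chroman-4-ones to give the R carbinol, would return to the route at 11; the C8 ketone is di-ortho-substituted and twisted out of conjugation, a poor substrate for this catalyst.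

Step 2. Alkylation of the ambident anion may go to oxygen, to the methyl-bearing carbon with dearomatisation, or twice, because all these sites are nucleophilic in the polyanion. Fallback by electrophilic substitution: from 3, Friedel–Crafts prenylation with 2-methylbut-3-en-2-ol and BF3·OEt2 in dioxane at rt, stopped before acid-induced chroman formation, attacks the only free ring carbon and returns to the route at 5; no new compound arises (entry F0).

Step 3. Site selectivity may be lost (silylation of an ortho hydroxyl or double silylation), because in 5 the para hydroxyl is flanked by two substituents. Fallback by reversing the order: from 3, silylation (TBSCl, imidazole, DMF, 0 °C) of the para hydroxyl, which there has a free neighbouring position, would give 1-[4-(tert-butyldimethylsilyloxy)-2,6-dihydroxy-3-methylphenyl]-3-phenylpropan-1-one F4. Ortho C-prenylation of its sodium phenoxide in a non-polar medium (NaH, PhMe, 4, 0 °C to rt) would return to the route at 6.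

## Further compounds

F1 | step 4 | 1-[5-(tert-butyldimethylsilyloxy)-7-hydroxy-2,2,6-trimethyl-3-(phenylselanyl)chroman-8-yl]-3-phenylpropan-1-one (racemic) | Cc1c(O)c(C(=O)CCc2ccccc2)c2c(c1O[Si](C)(C)C(C)(C)C)CC([Se]c1ccccc1)C(C)(C)O2
F2 | step 6 | 1-[5,7-bis(tert-butyldimethylsilyloxy)-4-hydroxy-2,2,6-trimethylchroman-8-yl]-3-phenylpropan-1-one (racemic) | Cc1c(O[Si](C)(C)C(C)(C)C)c(C(=O)CCc2ccccc2)c2c(c1O[Si](C)(C)C(C)(C)C)C(O)CC(C)(C)O2
F3 | step 6 | 5,7-bis(tert-butyldimethylsilyloxy)-2,2,6-trimethyl-8-(3-phenylpropanoyl)chroman-4-one | Cc1c(O[Si](C)(C)C(C)(C)C)c(C(=O)CCc2ccccc2)c2c(c1O[Si](C)(C)C(C)(C)C)C(=O)CC(C)(C)O2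
F0 | step 2 | none | none
F4 | step 3 | 1-[4-(tert-butyldimethylsilyloxy)-2,6-dihydroxy-3-methylphenyl]-3-phenylpropan-1-one | Cc1c(O[Si](C)(C)C(C)(C)C)cc(O)c(C(=O)CCc2ccccc2)c1O
A1 | alternative 1 | (R)-configured tethered precursor: 1-methoxy-2-methyl-1,3-bis(trimethylsilyloxy)buta-1,3-diene bearing at its terminus the CH(OTBS)CH2C(CH3)2O–C≡C–C(=O)CH=CHPh chain | COC(O[Si](C)(C)C)=C(C)C(O[Si](C)(C)C)=C[C@H](O[Si](C)(C)C(C)(C)C)CC(C)(C)OC#CC(=O)/C=C/c1ccccc1
A2 | alternative 1 | (E)-1-[(4R)-4-(tert-butyldimethylsilyloxy)-5,7-dihydroxy-2,2,6-trimethylchroman-8-yl]-3-phenylprop-2-en-1-one | Cc1c(O)c(C(=O)/C=C/c2ccccc2)c2c(c1O)[C@H](O[Si](C)(C)C(C)(C)C)CC(C)(C)O2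
A3 | alternative 2 | 3-(3,5-dihydroxy-4-methylphenoxy)-3-methylbutanal | Cc1c(O)cc(OC(C)(C)CC=O)cc1O
A4 | alternative 2 | (4R)-2,2,6-trimethylchroman-4,5,7-triol | Cc1c(O)cc2c(c1O)[C@H](O)CC(C)(C)O2
A5 | alternative 3 | (R)-2-diazo-1-[4-(tert-butyldimethylsilyloxy)-2,2-dimethyl-3,4-dihydro-2H-pyran-6-yl]ethan-1-one | O=C(C=[N+]=[N-])C1=C[C@H](O[Si](C)(C)C(C)(C)C)CC(C)(C)O1
A6 | alternative 3 | 1-(triisopropylsilyloxy)propyne | CC#CO[Si](C(C)C)(C(C)C)C(C)C
A7 | alternative 3 | (4R)-4-(tert-butyldimethylsilyloxy)-2,2,6-trimethyl-7-(triisopropylsilyloxy)chroman-5-ol | Cc1c(O[Si](C(C)C)(C(C)C)C(C)C)cc2c(c1O)[C@H](O[Si](C)(C)C(C)(C)C)CC(C)(C)O2
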